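## Retrosynthetic overview

1. Target 19 (13,14-dihydro-19(R)-hydroxy-PGE2) ⇐ C9 ketone from the 9α-alcohol; the 11-, 15- and 19-hydroxyls are carried as TBS ethers and freed last.
2. C5=C6 (Z) ⇐ Wittig reaction of a Corey-type lactol with the ylide of (4-carboxybutyl)triphenylphosphonium bromide.
3. C13–C14 ⇐ Horner–Wadsworth–Emmons reaction of Corey aldehyde benzoate with a β-ketophosphonate; C15 set by CBS reduction, then C13=C14 hydrogenated.
4. β-Ketophosphonate ⇐ γ-alkylation of the dianion of dimethyl (2-oxopropyl)phosphonate with an iodide made from (R)-butane-1,3-diol, which supplies C19.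
5. No ring is formed: the cyclopentane, with C8, C9, C11 and C12 already set, is bought as (−)-Corey lactone benzoate, and its lactone ring is opened in the Wittig step.

Assumption: compounds 1, 4, 7 and 15 are catalogue chemicals. TBS = tert-butyldimethylsilyl; positions are given in prostaglandin numbering (C1–C20).

## Route

Step 1
Reactants: 1 (R)-butane-1,3-diol
Product: 2 (2R)-4-iodobutan-2-ol
Conditions: I2 (1.05 equiv), PPh3 (1.05 equiv), imidazole, CH2Cl2, −10 → 0 °C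
Reagents that add atoms: iodine, SMILES: II
Why: Appel-type (Garegg–Samuelsson) iodination, in which the primary hydroxyl forms the alkoxyphosphonium ion much faster than the secondary one and is displaced by iodide, so the carbinol centre (later C19, R) is untouched.

Step 2
Reactants: 2 (2R)-4-iodobutan-2-ol
Product: 3 tert-butyl{[(2R)-4-iodobutan-2-yl]oxy}dimethylsilane
Conditions: TBSCl, imidazole, DMF, rt
Reagents that add atoms: tert-butyldimethylsilyl chloride (TBSCl), SMILES: CC(C)(C)[Si](C)(C)Cl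
Why: Silyl ether formation on the secondary alcohol with a weak base that does not trigger oxetane closure; the stereocentre is not involved.

Step 3
Reactants: 3 tert-butyl{[(2R)-4-iodobutan-2-yl]oxy}dimethylsilane; 4 dimethyl (2-oxopropyl)phosphonate
Product: 6 dimethyl [(6R)-6-(TBSO)-2-oxoheptyl]phosphonate, via phosphonate dianion 5 (not isolated)
Conditions: 4 (1.2 equiv), NaH, THF, 0 °C; n-BuLi, 0 °C; then 3, 0 °C → rt
Reagents that add atoms: none
Why: γ-Alkylation of a β-ketophosphonate dianion, in which the more basic terminal carbanion attacks the primary iodide by SN2 and the remote stereocentre is untouched.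

Step 4
Reactants: 7 (−)-Corey lactone benzoate, (3aR,4S,5R,6aS)-4-(hydroxymethyl)-2-oxohexahydro-2H-cyclopenta[b]furan-5-yl benzoate
Product: 8 (3aR,4R,5R,6aS)-4-formyl-2-oxohexahydro-2H-cyclopenta[b]furan-5-yl benzoate
Conditions: Dess–Martin periodinane, CH2Cl2, 0 °C → rt; crude aldehyde used at once
Reagents that add atoms: none
Why: Dess–Martin oxidation of the primary alcohol under non-basic conditions, which avoids β-elimination of the benzoate and epimerisation at C12.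

Step 5
Reactants: 8 (3aR,4R,5R,6aS)-4-formyl-2-oxohexahydro-2H-cyclopenta[b]furan-5-yl benzoate; 6 dimethyl [(6R)-6-(TBSO)-2-oxoheptyl]phosphonate
Product: 9 (3aR,4R,5R,6aS)-4-[(1E,7R)-7-(TBSO)-3-oxooct-1-en-1-yl]-2-oxohexahydro-2H-cyclopenta[b]furan-5-yl benzoate
Conditions: LiCl, i-Pr2NEt, MeCN, rt
Reagents that add atoms: none
Why: Horner–Wadsworth–Emmons olefination under Masamune–Roush conditions gives the E-enone with a base too weak to eliminate the β-benzoate; no new stereocentre is formed.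

Step 6
Reactants: 9 (3aR,4R,5R,6aS)-4-[(1E,7R)-7-(TBSO)-3-oxooct-1-en-1-yl]-2-oxohexahydro-2H-cyclopenta[b]furan-5-yl benzoate
Product: 10 (3aR,4R,5R,6aS)-4-[(1E,3S,7R)-7-(TBSO)-3-hydroxyoct-1-en-1-yl]-2-oxohexahydro-2H-cyclopenta[b]furan-5-yl benzoate
Conditions: (R)-Me-CBS oxazaborolidine, (3aR)-1-methyl-3,3-diphenyltetrahydro-1H,3H-pyrrolo[1,2-c][1,3,2]oxazaborole (0.3 equiv), BH3·SMe2 (0.7 equiv), THF, −20 °C; MeOH quench
Reagents that add atoms: none
Why: Corey–Bakshi–Shibata reduction, in which the (R)-oxazaborolidine–borane complex treats the alkenyl group as the large substituent and delivers hydride to the face that gives the 15S allylic alcohol (about 9:1 expected, minor 15R epimer removed on silica).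

Step 7
Reactants: 10 (3aR,4R,5R,6aS)-4-[(1E,3S,7R)-7-(TBSO)-3-hydroxyoct-1-en-1-yl]-2-oxohexahydro-2H-cyclopenta[b]furan-5-yl benzoate
Product: 11 (3aR,4R,5R,6aS)-4-[(3S,7R)-7-(TBSO)-3-hydroxyoctyl]-2-oxohexahydro-2H-cyclopenta[b]furan-5-yl benzoate
Conditions: H2 (1 atm), 5% Pd/C, EtOAc, Et3N (trace), rt
Reagents that add atoms: none
Why: Heterogeneous catalytic hydrogenation saturates the disubstituted C13=C14 alkene while the trace of amine suppresses allylic C–O hydrogenolysis and isomerisation, and C15 keeps its configuration (still S).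

Step 8
Reactants: 11 (3aR,4R,5R,6aS)-4-[(3S,7R)-7-(TBSO)-3-hydroxyoctyl]-2-oxohexahydro-2H-cyclopenta[b]furan-5-yl benzoate
Product: 12 (3aR,4R,5R,6aS)-5-hydroxy-4-[(3S,7R)-7-(TBSO)-3-hydroxyoctyl]hexahydro-2H-cyclopenta[b]furan-2-one
Conditions: K2CO3, MeOH, rt; then dilute HCl to pH 4
Reagents that add atoms: none
Why: Base-catalysed transesterification (methanolysis) removes the benzoate as methyl benzoate, and any lactone opened by methoxide recloses on acidification.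

Step 9
Reactants: 12 (3aR,4R,5R,6aS)-5-hydroxy-4-[(3S,7R)-7-(TBSO)-3-hydroxyoctyl]hexahydro-2H-cyclopenta[b]furan-2-one
Product: 13 (3aR,4R,5R,6aS)-5-(TBSO)-4-[(3S,7R)-3,7-bis(TBSO)octyl]hexahydro-2H-cyclopenta[b]furan-2-one
Conditions: TBSCl (3 equiv), imidazole, DMF, rt → 40 °C
Reagents that add atoms: tert-butyldimethylsilyl chloride (TBSCl), SMILES: CC(C)(C)[Si](C)(C)Cl
Why: Silyl ether formation on both secondary hydroxyls gives uniform protection that withstands hydride, ylide and oxidant and is removable without base.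

Step 10
Reactants: 13 (3aR,4R,5R,6aS)-5-(TBSO)-4-[(3S,7R)-3,7-bis(TBSO)octyl]hexahydro-2H-cyclopenta[b]furan-2-one
Product: 14 (3aR,4R,5R,6aS)-5-(TBSO)-4-[(3S,7R)-3,7-bis(TBSO)octyl]hexahydro-2H-cyclopenta[b]furan-2-ol (anomer mixture)
Conditions: i-Bu2AlH (1.2 equiv), toluene, −78 °C; MeOH, aq. potassium sodium tartrate (KNaC4H4O6)
Reagents that add atoms: none
Why: Partial reduction of the γ-lactone by the aluminium hydride at −78 °C stops at the tetrahedral aluminium hemiacetal, which gives the lactol on work-up.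

Step 11
Reactants: 14 (3aR,4R,5R,6aS)-5-(TBSO)-4-[(3S,7R)-3,7-bis(TBSO)octyl]hexahydro-2H-cyclopenta[b]furan-2-ol; 15 (4-carboxybutyl)triphenylphosphonium bromide
Product: 17 (5Z)-7-[(1R,2R,3R,5S)-3-(TBSO)-2-[(3S,7R)-3,7-bis(TBSO)octyl]-5-hydroxycyclopentyl]hept-5-enoic acid, via carboxylate ylide 16 (not isolated)
Conditions: 15 (3 equiv), KOt-Bu (6 equiv), THF, 0 °C; then 14, 0 °C → rt; dilute HCl to pH 4–5
Reagents that add atoms: none
Why: Wittig olefination of the open hydroxy-aldehyde form of the lactol with a non-stabilised ylide under lithium-free conditions gives the 5Z alkene and frees only the 9α-hydroxyl.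

Step 12
Reactants: 17 (5Z)-7-[(1R,2R,3R,5S)-3-(TBSO)-2-[(3S,7R)-3,7-bis(TBSO)octyl]-5-hydroxycyclopentyl]hept-5-enoic acid
Product: 18 (5Z)-7-[(1R,2R,3R)-3-(TBSO)-2-[(3S,7R)-3,7-bis(TBSO)octyl]-5-oxocyclopentyl]hept-5-enoic acid
Conditions: Dess–Martin periodinane, pyridine, CH2Cl2, 0 °C → rt
Reagents that add atoms: none
Why: Dess–Martin oxidation of the only free hydroxyl (C9) to the ketone under buffered conditions that neither epimerise C8 nor eliminate the C11 silyloxy group.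

Step 13
Reactants: 18 (5Z)-7-[(1R,2R,3R)-3-(TBSO)-2-[(3S,7R)-3,7-bis(TBSO)octyl]-5-oxocyclopentyl]hept-5-enoic acid
Product: 19 (5Z)-7-[(1R,2R,3R)-3-hydroxy-2-[(3S,7R)-3,7-dihydroxyoctyl]-5-oxocyclopentyl]hept-5-enoic acid (target, CNP0414125.1)
Conditions: HF·pyridine, MeCN, 0 °C → rt
Reagents that add atoms: none
Why: Fluoride-mediated desilylation of the three silyl ethers under mildly acidic conditions that the β-hydroxy ketone tolerates without dehydration or C8 epimerisation.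

## Compound list

1 | (R)-butane-1,3-diol | C[C@@H](O)CCO | starting material
2 | (2R)-4-iodobutan-2-ol | C[C@@H](O)CCI | intermediate
3 | tert-butyl{[(2R)-4-iodobutan-2-yl]oxy}dimethylsilane | C[C@@H](O[Si](C)(C)C(C)(C)C)CCI | intermediate
4 | dimethyl (2-oxopropyl)phosphonate | COP(=O)(OC)CC(C)=O | starting material
5 | sodium lithium 1,3-dianion of dimethyl (2-oxopropyl)phosphonate | [Na+].[Li+].COP(=O)(OC)[CH-]C(=O)[CH2-] | intermediate (not isolated)
6 | dimethyl [(6R)-6-(tert-butyldimethylsilyloxy)-2-oxoheptyl]phosphonate | COP(=O)(OC)CC(=O)CCC[C@@H](C)O[Si](C)(C)C(C)(C)C | intermediate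
7 | (3aR,4S,5R,6aS)-4-(hydroxymethyl)-2-oxohexahydro-2H-cyclopenta[b]furan-5-yl benzoate, (−)-Corey lactone benzoate | OC[C@H]1[C@H](OC(=O)c3ccccc3)C[C@@H]2OC(=O)C[C@H]12 | starting material
8 | (3aR,4R,5R,6aS)-4-formyl-2-oxohexahydro-2H-cyclopenta[b]furan-5-yl benzoate | O=C[C@H]1[C@H](OC(=O)c3ccccc3)C[C@@H]2OC(=O)C[C@H]12 | intermediate
9 | (3aR,4R,5R,6aS)-4-[(1E,7R)-7-(tert-butyldimethylsilyloxy)-3-oxooct-1-en-1-yl]-2-oxohexahydro-2H-cyclopenta[b]furan-5-yl benzoate | C[C@@H](O[Si](C)(C)C(C)(C)C)CCCC(=O)/C=C/[C@H]1[C@H](OC(=O)c3ccccc3)C[C@@H]2OC(=O)C[C@H]12 | intermediate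
10 | (3aR,4R,5R,6aS)-4-[(1E,3S,7R)-7-(tert-butyldimethylsilyloxy)-3-hydroxyoct-1-en-1-yl]-2-oxohexahydro-2H-cyclopenta[b]furan-5-yl benzoate | C[C@@H](O[Si](C)(C)C(C)(C)C)CCC[C@H](O)/C=C/[C@H]1[C@H](OC(=O)c3ccccc3)C[C@@H]2OC(=O)C[C@H]12 | intermediate
11 | (3aR,4R,5R,6aS)-4-[(3S,7R)-7-(tert-butyldimethylsilyloxy)-3-hydroxyoctyl]-2-oxohexahydro-2H-cyclopenta[b]furan-5-yl benzoate | C[C@@H](O[Si](C)(C)C(C)(C)C)CCC[C@H](O)CC[C@H]1[C@H](OC(=O)c3ccccc3)C[C@@H]2OC(=O)C[C@H]12 | intermediate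
12 | (3aR,4R,5R,6aS)-5-hydroxy-4-[(3S,7R)-7-(tert-butyldimethylsilyloxy)-3-hydroxyoctyl]hexahydro-2H-cyclopenta[b]furan-2-one | C[C@@H](O[Si](C)(C)C(C)(C)C)CCC[C@H](O)CC[C@H]1[C@H](O)C[C@@H]2OC(=O)C[C@H]12 | intermediate
13 | (3aR,4R,5R,6aS)-5-(tert-butyldimethylsilyloxy)-4-[(3S,7R)-3,7-bis(tert-butyldimethylsilyloxy)octyl]hexahydro-2H-cyclopenta[b]furan-2-one | C[C@@H](O[Si](C)(C)C(C)(C)C)CCC[C@H](O[Si](C)(C)C(C)(C)C)CC[C@H]1[C@H](O[Si](C)(C)C(C)(C)C)C[C@@H]2OC(=O)C[C@H]12 | intermediate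
14 | (3aR,4R,5R,6aS)-5-(tert-butyldimethylsilyloxy)-4-[(3S,7R)-3,7-bis(tert-butyldimethylsilyloxy)octyl]hexahydro-2H-cyclopenta[b]furan-2-ol (anomer mixture) | C[C@@H](O[Si](C)(C)C(C)(C)C)CCC[C@H](O[Si](C)(C)C(C)(C)C)CC[C@H]1[C@H](O[Si](C)(C)C(C)(C)C)C[C@@H]2OC(O)C[C@H]12 | intermediate
15 | (4-carboxybutyl)triphenylphosphonium bromide | OC(=O)CCCC[P+](c1ccccc1)(c1ccccc1)c1ccccc1.[Br-] | starting material
16 | potassium 5-(triphenyl-λ5-phosphanylidene)pentanoate | [K+].[O-]C(=O)CCCC=P(c1ccccc1)(c1ccccc1)c1ccccc1 | intermediate (not isolated)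
17 | (5Z)-7-[(1R,2R,3R,5S)-3-(tert-butyldimethylsilyloxy)-2-[(3S,7R)-3,7-bis(tert-butyldimethylsilyloxy)octyl]-5-hydroxycyclopentyl]hept-5-enoic acid | C[C@@H](O[Si](C)(C)C(C)(C)C)CCC[C@H](O[Si](C)(C)C(C)(C)C)CC[C@H]1[C@H](O[Si](C)(C)C(C)(C)C)C[C@H](O)[C@@H]1C/C=C\CCCC(=O)O | intermediate
18 | (5Z)-7-[(1R,2R,3R)-3-(tert-butyldimethylsilyloxy)-2-[(3S,7R)-3,7-bis(tert-butyldimethylsilyloxy)octyl]-5-oxocyclopentyl]hept-5-enoic acid | C[C@@H](O[Si](C)(C)C(C)(C)C)CCC[C@H](O[Si](C)(C)C(C)(C)C)CC[C@H]1[C@H](O[Si](C)(C)C(C)(C)C)CC(=O)[C@@H]1C/C=C\CCCC(=O)O | intermediate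
19 | (5Z)-7-[(1R,2R,3R)-3-hydroxy-2-[(3S,7R)-3,7-dihydroxyoctyl]-5-oxocyclopentyl]hept-5-enoic acid | C[C@@H](O)CCC[C@H](O)CC[C@H]1[C@H](O)CC(=O)[C@@H]1C/C=C\CCCC(=O)O | target

## Summary

Total step count: 13.
Longest linear sequence: 12 steps (1 → 2 → 3 → 6 → 9 → 10 → 11 → 12 → 13 → 14 → 17 → 18 → 19; step 4 lies on the shorter branch).

The three steps most likely to fail, each with its fallback:

The first is step 6, where the CBS reduction may give poor C15 selectivity. The fallback sets out from enone 9 and gives up reagent control. A Luche reduction (NaBH4, CeCl3·7H2O, MeOH, −40 °C) gives 10 together with the 15R allylic alcohol F1, and the two are separated on silica. Compound 10 goes on as in the route. F1 is hydrogenated (H2, 5% Pd/C, EtOAc) to the 15R saturated alcohol F2. F2 is inverted by a Mitsunobu reaction (PhCO2H, PPh3, DIAD, THF, 0 °C → rt) to the 15S dibenzoate F3. Methanolysis of both benzoates (K2CO3, MeOH) brings the material back to the route at diol 12, so both C15 epimers are used.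

The second is step 11, where the basic Wittig medium may shift the C11 silyl group to the 9-oxygen or give low conversion with the crowded lactol. The fallback sets out from diol 12 and postpones protection until after the olefination. Reduction with i-Bu2AlH (3.5 equiv, THF, −78 °C) gives the lactol diol F4. Wittig reaction with ylide 16 (5 equiv, THF, 0 °C → rt) gives the triol acid F5. The hindered 9α-hydroxyl, cis to the neighbouring side chain, is the slowest to silylate. TBSCl (2.2 equiv) and imidazole in DMF at −20 → 0 °C therefore protect the 11- and 15-hydroxyls selectively, with any silyl ester cleaved on aqueous work-up. This comes back to the route at 17.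

The third is step 13, where the final desilylation may dehydrate the β-hydroxy ketone to the cyclopentenone or stall at the secondary silyl ethers. The fallback sets out from 17 and removes the robust silyl groups before the sensitive ketone exists. HF·pyridine in MeCN at rt converts 17 into the tetraol acid F6. Selective silylation of the three unhindered hydroxyls (Et3SiCl, pyridine, −30 °C, silyl ester cleaved on work-up) gives the tris(triethylsilyl) ether F7 with the 9-hydroxyl free. Dess–Martin oxidation (pyridine, CH2Cl2, 0 °C) gives the ketone F8. Its triethylsilyl ethers fall off in AcOH/THF/H2O at rt, conditions under which E-type prostaglandins are stable, and this comes back to the route at 19.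

Further compounds

F1 | step 6 | (3aR,4R,5R,6aS)-4-[(1E,3R,7R)-7-(tert-butyldimethylsilyloxy)-3-hydroxyoct-1-en-1-yl]-2-oxohexahydro-2H-cyclopenta[b]furan-5-yl benzoate | C[C@@H](O[Si](C)(C)C(C)(C)C)CCC[C@@H](O)/C=C/[C@H]1[C@H](OC(=O)c3ccccc3)C[C@@H]2OC(=O)C[C@H]12
F2 | step 6 | (3aR,4R,5R,6aS)-4-[(3R,7R)-7-(tert-butyldimethylsilyloxy)-3-hydroxyoctyl]-2-oxohexahydro-2H-cyclopenta[b]furan-5-yl benzoate | C[C@@H](O[Si](C)(C)C(C)(C)C)CCC[C@@H](O)CC[C@H]1[C@H](OC(=O)c3ccccc3)C[C@@H]2OC(=O)C[C@H]12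
F3 | step 6 | (3S,7R)-1-[(3aR,4R,5R,6aS)-5-(benzoyloxy)-2-oxohexahydro-2H-cyclopenta[b]furan-4-yl]-7-(tert-butyldimethylsilyloxy)octan-3-yl benzoate | C[C@@H](O[Si](C)(C)C(C)(C)C)CCC[C@H](OC(=O)c4ccccc4)CC[C@H]1[C@H](OC(=O)c3ccccc3)C[C@@H]2OC(=O)C[C@H]12
F4 | step 11 | (3aR,4R,5R,6aS)-4-[(3S,7R)-7-(tert-butyldimethylsilyloxy)-3-hydroxyoctyl]hexahydro-2H-cyclopenta[b]furan-2,5-diol (anomer mixture) | C[C@@H](O[Si](C)(C)C(C)(C)C)CCC[C@H](O)CC[C@H]1[C@H](O)C[C@@H]2OC(O)C[C@H]12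
F5 | step 11 | (5Z)-7-[(1R,2R,3R,5S)-2-[(3S,7R)-7-(tert-butyldimethylsilyloxy)-3-hydroxyoctyl]-3,5-dihydroxycyclopentyl]hept-5-enoic acid | C[C@@H](O[Si](C)(C)C(C)(C)C)CCC[C@H](O)CC[C@H]1[C@H](O)C[C@H](O)[C@@H]1C/C=C\CCCC(=O)O
F6 | step 13 | (5Z)-7-[(1R,2R,3R,5S)-2-[(3S,7R)-3,7-dihydroxyoctyl]-3,5-dihydroxycyclopentyl]hept-5-enoic acid | C[C@@H](O)CCC[C@H](O)CC[C@H]1[C@H](O)C[C@H](O)[C@@H]1C/C=C\CCCC(=O)O
F7 | step 13 | (5Z)-7-[(1R,2R,3R,5S)-5-hydroxy-3-(triethylsilyloxy)-2-[(3S,7R)-3,7-bis(triethylsilyloxy)octyl]cyclopentyl]hept-5-enoic acid | C[C@@H](O[Si](CC)(CC)CC)CCC[C@H](O[Si](CC)(CC)CC)CC[C@H]1[C@H](O[Si](CC)(CC)CC)C[C@H](O)[C@@H]1C/C=C\CCCC(=O)O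
F8 | step 13 | (5Z)-7-[(1R,2R,3R)-5-oxo-3-(triethylsilyloxy)-2-[(3S,7R)-3,7-bis(triethylsilyloxy)octyl]cyclopentyl]hept-5-enoic acid | C[C@@H](O[Si](CC)(CC)CC)CCC[C@H](O[Si](CC)(CC)CC)CC[C@H]1[C@H](O[Si](CC)(CC)CC)CC(=O)[C@@H]1C/C=C\CCCC(=O)O
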